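**Strategy.** The oxocane of the 2,8-dioxabicyclo[5.2.1]decane carries bromine at C10 and C12 on either side of the C11 methylene (chain numbering from the alkyne carbon C1): a masked aldol. The eight-membered ring is therefore closed late, on an all-cis tetrahydrofuran, by a samarium diiodide Reformatsky-type aldol between C11 of a bromomethyl ketone (C12) carried on the C7 ether oxygen and a C10 aldehyde on C9. One operation forms C10–C11, the oxocane and the C10 carbinol under chelation control; hydroxyl-directed reduction and double invertive bromination then deliver the 1,3-dibromide. The tetrahydrofuran stereocentres derive from a glutamic-acid lactone, C13 from (R)-1,2-epoxybutane.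

Key step: step 10

Remark: atom labels C1–C15 follow the chain from the alkyne terminus (C6, C7, C9 in the tetrahydrofuran; C10–C13 in the oxocane); the etherification of step 4 and both bromide displacements of step 12 are assumed to run as clean SN2 inversions.

Step 1
Reactants: 1 (R)-1,2-epoxybutane
Product: 3 (R)-pent-1-en-3-ol, via sulfonium betaine 2 (not isolated)
Conditions: Me3S+ I− (3 equiv), n-BuLi (2.9 equiv), THF, −10 °C → rt
Reagents that add atoms: trimethylsulfonium iodide, C[S+](C)C.[I-]
Why: Dimethylsulfonium methylide opens the terminal epoxide at CH2 and a second equivalent converts the betaine into the one-carbon-homologated allylic alkoxide with loss of Me2S (epoxide-to-allylic-alcohol homologation), so the future C13 centre is never touched.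

Step 2
Reactants: 4 (S)-5-(hydroxymethyl)dihydrofuran-2(3H)-one
Product: 5 (S)-5-{[(tert-butyldiphenylsilyl)oxy]methyl}dihydrofuran-2(3H)-one
Conditions: t-BuPh2SiCl, imidazole, DMF, 0 °C → rt
Reagents that add atoms: tert-butyl(chloro)diphenylsilane, CC(C)(C)[Si](Cl)(c1ccccc1)c1ccccc1
Why: Standard silylation of the primary alcohol (future C10–OH) gives a group that survives enolate, triflate, hydride and Lewis-acid steps.

Step 3
Reactants: 5 silyl lactone
Product: 7 (3R,5S)-5-{[(tert-butyldiphenylsilyl)oxy]methyl}-3-hydroxydihydrofuran-2(3H)-one (3,5-trans), via sodium enolate 6 (not isolated)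
Conditions: NaN(SiMe3)2, THF, −78 °C; then 3-phenyl-2-(phenylsulfonyl)oxaziridine, −78 °C; AcOH quench
Reagents that add atoms: 3-phenyl-2-(phenylsulfonyl)oxaziridine, O=S(=O)(N1OC1c1ccccc1)c1ccccc1
Why: Electrophilic enolate hydroxylation should occur on the face anti to the C5 silyloxymethyl group and give the trans α-hydroxy lactone, which is the epimer needed for the inversion in step 4.

Step 4
Reactants: 7 trans-hydroxy lactone; 3 (R)-pent-1-en-3-ol
Product: 9 (3S,5S)-5-{[(tert-butyldiphenylsilyl)oxy]methyl}-3-{[(3R)-pent-1-en-3-yl]oxy}dihydrofuran-2(3H)-one (3,5-cis), via lactone triflate 8 (not isolated)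
Conditions: Tf2O, 2,6-di-tert-butyl-4-methylpyridine, CH2Cl2, −78 → 0 °C; then 3 (3 equiv), 0 °C → rt
Reagents that add atoms: none
Why: SN2 displacement of the α-carbonyl triflate by the neutral secondary alcohol (Williamson-type etherification of an α-triflyloxy ester under non-basic conditions) should invert C7 from trans to cis and form the C7–O–C13 ether with C13 unchanged.

Step 5
Reactants: 9 cis ether lactone
Product: 11 (3S,5S)-5-{[(tert-butyldiphenylsilyl)oxy]methyl}-3-{[(3R)-pent-1-en-3-yl]oxy}tetrahydrofuran-2-yl acetate (anomer mixture), via aluminium lactolate 10 (not isolated)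
Conditions: i-Bu2AlH, CH2Cl2, −78 °C; then pyridine, DMAP, Ac2O, −78 → 0 °C
Reagents that add atoms: acetic anhydride, CC(=O)OC(C)=O
Why: Half-reduction of the lactone and in-situ acetylation of the aluminium lactolate (reductive acetylation) gives the glycosyl-type acetate without ring opening.

Step 6
Reactants: 11 lactol acetate; 12 tert-butyl[(1-methoxyethenyl)oxy]dimethylsilane
Product: 14 methyl 2-[(2S,3S,5S)-5-{[(tert-butyldiphenylsilyl)oxy]methyl}-3-{[(3R)-pent-1-en-3-yl]oxy}tetrahydrofuran-2-yl]acetate (all-cis), via ring oxocarbenium triflate 13 (not isolated)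
Conditions: 12 (2 equiv), Me3SiOTf (0.2 equiv), CH2Cl2, −78 °C
Reagents that add atoms: none
Why: Mukaiyama-type C-glycosylation, in which inside attack on the oxocarbenium envelope that holds the C7 alkoxy and C9 silyloxymethyl groups pseudo-equatorial should place the new C6 substituent cis to both (1,2-cis rule for 2-alkoxy five-membered oxocarbenium ions).

Step 7
Reactants: 14 silyl ether ester
Product: 15 methyl 2-[(2S,3S,5S)-5-(hydroxymethyl)-3-{[(3R)-pent-1-en-3-yl]oxy}tetrahydrofuran-2-yl]acetate
Conditions: Bu4NF, AcOH, THF, 0 °C → rt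
Reagents that add atoms: none
Why: Buffered fluoride desilylation frees the C10 hydroxyl before the bromohydrin is made, so that no epoxide can form from a bromohydrin under fluoride.

Step 8
Reactants: 15 alkenyl alcohol
Product: 16 methyl 2-[(2S,3S,5S)-3-{[(3R)-1-bromo-2-hydroxypentan-3-yl]oxy}-5-(hydroxymethyl)tetrahydrofuran-2-yl]acetate (C12 epimer mixture)
Conditions: NBS, DMSO/H2O, 0 °C
Reagents that add atoms: N-bromosuccinimide, O=C1CCC(=O)N1Br; water, O
Why: Bromohydrin formation on the only alkene should follow Markovnikov opening of the bromonium ion by water (Br on terminal C11, OH on C12), and the C12 configuration is irrelevant because it is oxidised next.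

Step 9
Reactants: 16 bromohydrin diol
Product: 17 methyl 2-[(2S,3S,5S)-3-{[(3R)-1-bromo-2-oxopentan-3-yl]oxy}-5-formyltetrahydrofuran-2-yl]acetate
Conditions: Dess–Martin periodinane (3 equiv), NaHCO3, CH2Cl2, 0 °C → rt
Reagents that add atoms: none
Why: One buffered, non-epimerising oxidation converts the primary alcohol into the C10 aldehyde and the secondary bromohydrin into the C12 bromomethyl ketone.

Step 10
Reactants: 17 bromo keto aldehyde
Product: 19 methyl 2-[(1S,3R,6R,7S,9S)-3-ethyl-6-hydroxy-4-oxo-2,8-dioxabicyclo[5.2.1]decan-9-yl]acetate, via samarium enolate 18 (not isolated)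
Conditions: SmI2 (2.2 equiv), THF, slow addition of 17 to 0.005 M final concentration, −78 °C; then aq. NH4Cl
Reagents that add atoms: none
Why: Two single-electron transfers from divalent samarium cleave the C11–Br bond and give, regiospecifically, the trivalent samarium enolate 18 of the C12 ketone, which adds through C11 to the C10 aldehyde (intramolecular Reformatsky-type aldol, the closest known reaction type being SmI2-mediated closure of eight- and nine-membered carbocycles and cyclic ethers from bromo ketone aldehydes). The oxocane is closed in an 8-(enolexo)-exo-trig aldol mode across the cis-disposed C7 oxygen and C9 of the tetrahydrofuran, which turns the monocycle into the bridged 2,8-dioxabicyclo[5.2.1]decane. The new C10 stereocentre is set by chelation: the oxophilic samarium holds the enolate oxygen, the aldehyde oxygen and the tetrahydrofuran oxygen together, so the carbonyl oxygen lies gauche to the C9–O bond while C11, which can only arrive from the tether side anti to H9, attacks the exposed face and should give the 10R carbinol. The step needs chemoselective C–Br reduction in the presence of the aldehyde, the methyl ester and the α-alkoxy ketone, which the much faster reduction of the α-bromo ketone at −78 °C with only 2.2 equiv of SmI2 and no proton source should provide. It also needs ring closure to outrun intermolecular aldol addition, which high dilution, the cis arrangement of both arms on the five-membered ring and the gathering of four oxygen atoms around samarium should secure.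

Step 11
Reactants: 19 bicyclic ketol
Product: 21 methyl 2-[(1S,3R,4R,6R,7S,9S)-3-ethyl-4,6-dihydroxy-2,8-dioxabicyclo[5.2.1]decan-9-yl]acetate, via alkoxy diacetoxyborohydride 20 (not isolated)
Conditions: Me4NBH(OAc)3, MeCN/AcOH (1:1), −35 °C
Reagents that add atoms: none
Why: Evans–Saksena reduction, in which hydride is delivered internally from the C10-bound borohydride to the same face of the C12 ketone, so the new C12 hydroxyl should end trans to the C10 hydroxyl (1,3-anti diol, 12R).

Step 12
Reactants: 21 anti-1,3-diol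
Product: 22 methyl 2-[(1S,3R,4S,6S,7S,9S)-4,6-dibromo-3-ethyl-2,8-dioxabicyclo[5.2.1]decan-9-yl]acetate
Conditions: CBr4 (5 equiv), P(n-C8H17)3 (5 equiv), toluene, 70 °C
Reagents that add atoms: carbon tetrabromide, BrC(Br)(Br)Br
Why: Two Appel-type SN2 displacements of the oxyphosphonium groups by bromide should invert C10 and C12 (10R,12R diol to 10S,12S dibromide), as established for secondary carbinols next to ring oxygen in medium-ring bromo ethers.

Step 13
Reactants: 22 dibromo ester
Product: 24 2-[(1S,3R,4S,6S,7S,9S)-4,6-dibromo-3-ethyl-2,8-dioxabicyclo[5.2.1]decan-9-yl]acetaldehyde, via aluminium hemiacetal 23 (not isolated)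
Conditions: i-Bu2AlH (1.1 equiv), CH2Cl2, −78 °C; aq. KNaC4H4O6 (potassium sodium tartrate)
Reagents that add atoms: none
Why: At −78 °C the tetrahedral aluminium hemiacetal persists until work-up, so the methyl ester should stop at the C4 aldehyde, and secondary bromides are inert to the hydride.

Step 14
Reactants: 24 aldehyde; 25 1,3-bis(triisopropylsilyl)propyne
Product: 27 (1S,3R,4S,6S,7S,9S)-4,6-dibromo-3-ethyl-9-[(2Z)-5-(triisopropylsilyl)pent-2-en-4-yn-1-yl]-2,8-dioxabicyclo[5.2.1]decane, via lithium beta-silyl alkoxide 26 (not isolated)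
Conditions: 25, n-BuLi, THF, −78 °C; then 24, −78 °C → rt
Reagents that add atoms: none
Why: Peterson olefination with the lithiated bis-silyl propyne, in which the bulky silyl groups favour the adduct whose syn-elimination gives the Z-enyne.

Step 15
Reactants: 27 silyl enyne
Product: 28 (1S,3R,4S,6S,7S,9S)-4,6-dibromo-3-ethyl-9-[(2Z)-pent-2-en-4-yn-1-yl]-2,8-dioxabicyclo[5.2.1]decane (target)
Conditions: Bu4NF, THF, 0 °C
Reagents that add atoms: none
Why: Fluoride cleaves the alkynyl C–Si bond at 0 °C, where the secondary bromides and the Z-alkene should be unaffected.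

**Compound list**

1 | (R)-1,2-epoxybutane | CC[C@@H]1CO1 | starting material
2 | (R)-1-(dimethylsulfonio)pentan-3-olate (betaine) | CC[C@@H]([O-])CC[S+](C)C | intermediate
3 | (R)-pent-1-en-3-ol | CC[C@@H](O)C=C | intermediate
4 | (S)-5-(hydroxymethyl)dihydrofuran-2(3H)-one | O=C1O[C@H](CO)CC1 | starting material
5 | (S)-5-{[(tert-butyldiphenylsilyl)oxy]methyl}dihydrofuran-2(3H)-one | O=C1O[C@H](CO[Si](c2ccccc2)(c2ccccc2)C(C)(C)C)CC1 | intermediate
6 | sodium enolate of 5 | [Na+].[O-]C1=CC[C@@H](CO[Si](c2ccccc2)(c2ccccc2)C(C)(C)C)O1 | intermediate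
7 | (3R,5S)-5-{[(tert-butyldiphenylsilyl)oxy]methyl}-3-hydroxydihydrofuran-2(3H)-one | O=C1O[C@H](CO[Si](c2ccccc2)(c2ccccc2)C(C)(C)C)C[C@H]1O | intermediate
8 | (3R,5S)-3-triflate of 7 | O=C1O[C@H](CO[Si](c2ccccc2)(c2ccccc2)C(C)(C)C)C[C@H]1OS(=O)(=O)C(F)(F)F | intermediate
9 | (3S,5S)-5-{[(tert-butyldiphenylsilyl)oxy]methyl}-3-{[(3R)-pent-1-en-3-yl]oxy}dihydrofuran-2(3H)-one | O=C1O[C@H](CO[Si](c2ccccc2)(c2ccccc2)C(C)(C)C)C[C@@H]1O[C@H](CC)C=C | intermediate
10 | diisobutylaluminium lactolate of 9 | CC(C)C[Al](CC(C)C)OC1O[C@H](CO[Si](c2ccccc2)(c2ccccc2)C(C)(C)C)C[C@@H]1O[C@H](CC)C=C | intermediate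
11 | (3S,5S)-5-{[(tert-butyldiphenylsilyl)oxy]methyl}-3-{[(3R)-pent-1-en-3-yl]oxy}tetrahydrofuran-2-yl acetate | CC(=O)OC1O[C@H](CO[Si](c2ccccc2)(c2ccccc2)C(C)(C)C)C[C@@H]1O[C@H](CC)C=C | intermediate
12 | tert-butyl[(1-methoxyethenyl)oxy]dimethylsilane | C=C(OC)O[Si](C)(C)C(C)(C)C | starting material
13 | ring oxocarbenium triflate from 11 | [CH]1=[O+][C@H](CO[Si](c2ccccc2)(c2ccccc2)C(C)(C)C)C[C@@H]1O[C@H](CC)C=C.[O-]S(=O)(=O)C(F)(F)F | intermediate
14 | methyl 2-[(2S,3S,5S)-5-{[(tert-butyldiphenylsilyl)oxy]methyl}-3-{[(3R)-pent-1-en-3-yl]oxy}tetrahydrofuran-2-yl]acetate | COC(=O)C[C@@H]1O[C@H](CO[Si](c2ccccc2)(c2ccccc2)C(C)(C)C)C[C@@H]1O[C@H](CC)C=C | intermediate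
15 | methyl 2-[(2S,3S,5S)-5-(hydroxymethyl)-3-{[(3R)-pent-1-en-3-yl]oxy}tetrahydrofuran-2-yl]acetate | COC(=O)C[C@@H]1O[C@H](CO)C[C@@H]1O[C@H](CC)C=C | intermediate
16 | methyl 2-[(2S,3S,5S)-3-{[(3R)-1-bromo-2-hydroxypentan-3-yl]oxy}-5-(hydroxymethyl)tetrahydrofuran-2-yl]acetate (C12 epimers) | COC(=O)C[C@@H]1O[C@H](CO)C[C@@H]1O[C@H](CC)C(O)CBr | intermediate
17 | methyl 2-[(2S,3S,5S)-3-{[(3R)-1-bromo-2-oxopentan-3-yl]oxy}-5-formyltetrahydrofuran-2-yl]acetate | COC(=O)C[C@@H]1O[C@H](C=O)C[C@@H]1O[C@H](CC)C(=O)CBr | intermediate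
18 | samarium enolate of 17 (trivalent samarium, diiodide) | COC(=O)C[C@@H]1O[C@H](C=O)C[C@@H]1O[C@H](CC)C(=C)O[Sm](I)I | intermediate
19 | methyl 2-[(1S,3R,6R,7S,9S)-3-ethyl-6-hydroxy-4-oxo-2,8-dioxabicyclo[5.2.1]decan-9-yl]acetate | COC(=O)C[C@@H]1O[C@H]2C[C@@H]1O[C@H](CC)C(=O)C[C@H]2O | intermediate
20 | tetramethylammonium C10-alkoxy(diacetoxy)borohydride of 19 | COC(=O)C[C@@H]1O[C@H]2C[C@@H]1O[C@H](CC)C(=O)C[C@H]2O[BH-](OC(C)=O)OC(C)=O.C[N+](C)(C)C | intermediate
21 | methyl 2-[(1S,3R,4R,6R,7S,9S)-3-ethyl-4,6-dihydroxy-2,8-dioxabicyclo[5.2.1]decan-9-yl]acetate | COC(=O)C[C@@H]1O[C@H]2C[C@@H]1O[C@H](CC)[C@H](O)C[C@H]2O | intermediate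
22 | methyl 2-[(1S,3R,4S,6S,7S,9S)-4,6-dibromo-3-ethyl-2,8-dioxabicyclo[5.2.1]decan-9-yl]acetate | COC(=O)C[C@@H]1O[C@H]2C[C@@H]1O[C@H](CC)[C@@H](Br)C[C@@H]2Br | intermediate
23 | diisobutylaluminium hemiacetal of 22 | COC(O[Al](CC(C)C)CC(C)C)C[C@@H]1O[C@H]2C[C@@H]1O[C@H](CC)[C@@H](Br)C[C@@H]2Br | intermediate
24 | 2-[(1S,3R,4S,6S,7S,9S)-4,6-dibromo-3-ethyl-2,8-dioxabicyclo[5.2.1]decan-9-yl]acetaldehyde | O=CC[C@@H]1O[C@H]2C[C@@H]1O[C@H](CC)[C@@H](Br)C[C@@H]2Br | intermediate
25 | 1,3-bis(triisopropylsilyl)propyne | CC(C)[Si](C(C)C)(C(C)C)CC#C[Si](C(C)C)(C(C)C)C(C)C | starting material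
26 | lithium beta-silyl alkoxide adduct of 24 (diastereomers) | [Li]OC(C[C@@H]1O[C@H]2C[C@@H]1O[C@H](CC)[C@@H](Br)C[C@@H]2Br)C(C#C[Si](C(C)C)(C(C)C)C(C)C)[Si](C(C)C)(C(C)C)C(C)C | intermediate
27 | (1S,3R,4S,6S,7S,9S)-4,6-dibromo-3-ethyl-9-[(2Z)-5-(triisopropylsilyl)pent-2-en-4-yn-1-yl]-2,8-dioxabicyclo[5.2.1]decane | CC(C)[Si](C(C)C)(C(C)C)C#C/C=C\C[C@@H]1O[C@H]2C[C@@H]1O[C@H](CC)[C@@H](Br)C[C@@H]2Br | intermediate
28 | (1S,3R,4S,6S,7S,9S)-4,6-dibromo-3-ethyl-9-[(2Z)-pent-2-en-4-yn-1-yl]-2,8-dioxabicyclo[5.2.1]decane | C#C/C=C\C[C@@H]1O[C@H]2C[C@@H]1O[C@H](CC)[C@@H](Br)C[C@@H]2Br | target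

**Step count.** 15 steps in total. The longest linear sequence is 14 steps (steps 2–15 from lactone 4); step 1 is a one-step side branch.

**Steps most likely to fail**

Step 10 (key ring closure). The samarium enolate may be protonated or add intermolecularly faster than the eight-membered ring closes, the α-alkoxy ketone may be cleaved reductively, or a non-chelated approach may give poor facial selectivity at C10. The fallback sets out from 17 and still closes the ring through C10–C11, but as an olefination. PPh3 in MeCN converts the bromo ketone into the acylmethyl phosphonium bromide F1. Et3N in toluene at high dilution and 80 °C gives the stabilised ylide, whose intramolecular Wittig reaction with the C10 aldehyde gives the bicyclic Z-enone F2. Conjugate borylation (CuCl, NaOt-Bu, a chiral Josiphos-type bisphosphine chosen for the 10R face, B2pin2, MeOH, THF) gives the β-boryl ketone F3. Oxidation with NaBO3·4H2O proceeds with retention and comes back to the route at ketol 19.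

Step 12 (double bromination). The second displacement may be intercepted by the neighbouring hydroxyl or by transannular participation of a ring oxygen, or elimination may compete during the slower second substitution. The fallback sets out from 19 and brominates one centre at a time with the other oxygen masked. Et3SiCl and imidazole give the C10 triethylsilyl ether F4. Corey–Bakshi–Shibata reduction (BH3·SMe2, the oxazaborolidine enantiomer that delivers the 12R alcohol) gives the silyl ether alcohol F5. CBr4 and P(n-C8H17)3 with pyridine give the 12S bromide F6. HF·pyridine frees the C10 alcohol F7. A second Appel reaction on this single alcohol comes back to the route at dibromide 22.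

Step 4 (etherification). The weakly nucleophilic secondary alcohol may displace the triflate too slowly, so that elimination to the butenolide or triflate decomposition takes over. The fallback sets out from 7 and forms the ether by allylic substitution, with the lactone alcohol as nucleophile. Mitsunobu inversion (PPh3, diisopropyl azodicarboxylate, 4-nitrobenzoic acid) gives the cis 4-nitrobenzoate F8. Et3N in MeOH gives the cis hydroxy lactone F9. (E)-Pent-2-en-1-ol with ClCO2Me and pyridine gives methyl (E)-pent-2-en-1-yl carbonate F10. The copper alkoxide of F9 (LiN(SiMe3)2, CuI) then reacts with F10 under [Ir(cod)Cl]2 and a chiral phosphoramidite ligand chosen for the 13R branched ether. This catalyst-controlled branched-selective allylic etherification comes back to the route at ether 9.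

**Further compounds**

F1 | step 10 | {(3R)-3-{[(2S,3S,5S)-5-formyl-2-(2-methoxy-2-oxoethyl)tetrahydrofuran-3-yl]oxy}-2-oxopentyl}triphenylphosphonium bromide | COC(=O)C[C@@H]1O[C@H](C=O)C[C@@H]1O[C@H](CC)C(=O)C[P+](c2ccccc2)(c2ccccc2)c2ccccc2.[Br-]
F2 | step 10 | methyl 2-[(1S,3R,5Z,7S,9S)-3-ethyl-4-oxo-2,8-dioxabicyclo[5.2.1]dec-5-en-9-yl]acetate | COC(=O)C[C@@H]1O[C@H]2C[C@@H]1O[C@H](CC)C(=O)/C=C\2
F3 | step 10 | methyl 2-[(1S,3R,7S,9S)-3-ethyl-4-oxo-6-(4,4,5,5-tetramethyl-1,3,2-dioxaborolan-2-yl)-2,8-dioxabicyclo[5.2.1]decan-9-yl]acetate (C6 configured as in 19) | COC(=O)C[C@@H]1O[C@H]2C[C@@H]1O[C@H](CC)C(=O)C[C@H]2B3OC(C)(C)C(C)(C)O3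
F4 | step 12 | C10 triethylsilyl ether of ketol 19 | COC(=O)C[C@@H]1O[C@H]2C[C@@H]1O[C@H](CC)C(=O)C[C@H]2O[Si](CC)(CC)CC
F5 | step 12 | (12R)-alcohol, C10 triethylsilyl ether | COC(=O)C[C@@H]1O[C@H]2C[C@@H]1O[C@H](CC)[C@H](O)C[C@H]2O[Si](CC)(CC)CC
F6 | step 12 | (12S)-bromide, C10 triethylsilyl ether | COC(=O)C[C@@H]1O[C@H]2C[C@@H]1O[C@H](CC)[C@@H](Br)C[C@H]2O[Si](CC)(CC)CC
F7 | step 12 | (12S)-bromide, (10R)-alcohol | COC(=O)C[C@@H]1O[C@H]2C[C@@H]1O[C@H](CC)[C@@H](Br)C[C@H]2O
F8 | step 4 | (3S,5S)-5-{[(tert-butyldiphenylsilyl)oxy]methyl}-2-oxotetrahydrofuran-3-yl 4-nitrobenzoate | O=C1O[C@H](CO[Si](c2ccccc2)(c2ccccc2)C(C)(C)C)C[C@@H]1OC(=O)c3ccc(cc3)[N+](=O)[O-]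
F9 | step 4 | (3S,5S)-5-{[(tert-butyldiphenylsilyl)oxy]methyl}-3-hydroxydihydrofuran-2(3H)-one | O=C1O[C@H](CO[Si](c2ccccc2)(c2ccccc2)C(C)(C)C)C[C@@H]1O
F10 | step 4 | methyl (E)-pent-2-en-1-yl carbonate | CC/C=C/COC(=O)OC
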